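**Retrosynthetic overview**

- The strategy rests on ring A of this 3-arylcoumarin: C8, which carries the 1,1-dimethylallyl group, lies between O1 and the 7-OH and para to the 5-OMe. Ring A is therefore a C2-symmetric 2-(1,1-dimethylallyl)-5-methoxyresorcinol whose two free CH carbons (future C4a and C6) and two hydroxyls (future O1 and 7-OH) are interchangeable.
- The pyranone is cut at C4–C4a (C–C bond) and O1–C2 (acyl transfer). C2, C3 and C4 arrive with ring B as a 3-(methoxymethylene)benzofuran-2(3H)-one, in which the 2'-oxygen holds the C2 carboxyl as a five-membered lactone.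
- Ring A fragment: 5-methoxyresorcinol, bis-MOM ether, lithiation and bromination between the acetal oxygens, branched-selective Suzuki–Miyaura coupling with prenylboronic ester, acetal removal.
- Ring B fragment: 2,4-dihydroxyphenylacetic acid, lactonisation, then methoxymethylenation with concurrent acetylation of the remaining phenol.
- Ring order: both benzene rings are bought, the furanone is closed first as a temporary bridge, and the pyranone is closed last as that bridge opens. Acetate methanolysis finishes the synthesis.

Key step: step 7

Assumption: the four starting materials are taken as purchasable; the ring B enol ether is drawn as its E isomer by analogy with the unsubstituted compound, and its geometry has no consequence because it is lost in the annulation.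

**Route**

Step 1
Reactants: 1 5-methoxyresorcinol (5-methoxybenzene-1,3-diol)
Product: 2 1-methoxy-3,5-bis(methoxymethoxy)benzene
Conditions: NaH (2.4 equiv), MOMCl (2.4 equiv), DMF, 0 °C to rt
Reagents that add atoms: chloromethyl methyl ether, COCCl
Why: Williamson-type O-alkylation of both phenoxides by the hard α-chloro ether should give the bis(acetal), whose two OCH2OMe groups later direct metalation to the carbon between them.

Step 2
Reactants: 2 1-methoxy-3,5-bis(methoxymethoxy)benzene
Product: 4 2-bromo-5-methoxy-1,3-bis(methoxymethoxy)benzene, via aryllithium 3 (not isolated)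
Conditions: n-BuLi (1.1 equiv), THF, 0 °C, 1 h; then BrCH2CH2Br, −78 °C to rt
Reagents that add atoms: 1,2-dibromoethane, BrCCBr
Why: Directed ortho-metalation should occur at the carbon flanked by both chelating acetal groups (a stronger director pair than acetal plus methoxyl), and the aryllithium then takes bromine from 1,2-dibromoethane with loss of ethene.

Step 3
Reactants: 4 2-bromo-5-methoxy-1,3-bis(methoxymethoxy)benzene; 5 prenylboronic acid pinacol ester (4,4,5,5-tetramethyl-2-(3-methylbut-2-en-1-yl)-1,3,2-dioxaborolane)
Product: 6 5-methoxy-1,3-bis(methoxymethoxy)-2-(2-methylbut-3-en-2-yl)benzene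
Conditions: Pd(OAc)2 (5 mol %), t-BuXPhos (10 mol %), aq. K3PO4, THF, 40 °C
Reagents that add atoms: none
Why: Suzuki–Miyaura coupling in its γ-selective mode, in which SE2' transmetalation of the 3,3-disubstituted allylboronate places palladium on the tertiary carbon and a bulky biarylphosphine (2-di-tert-butylphosphino-2',4',6'-triisopropylbiphenyl as first choice, to be confirmed by a short ligand screen) should force reductive elimination before σ–π–σ isomerisation, giving the branched 1,1-dimethylallyl arene.

Step 4
Reactants: 6 5-methoxy-1,3-bis(methoxymethoxy)-2-(2-methylbut-3-en-2-yl)benzene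
Product: 7 5-methoxy-2-(2-methylbut-3-en-2-yl)benzene-1,3-diol (symmetric ring A fragment)
Conditions: HCl (cat., 0.5 M in MeOH), 20–25 °C
Reagents that add atoms: none
Why: Acid-catalysed acetal exchange with methanol should release both phenols as dimethoxymethane is formed, under conditions too mild to protonate the monosubstituted alkene or the ipso carbon of the tertiary allyl group.

Step 5
Reactants: 8 2,4-dihydroxyphenylacetic acid
Product: 9 6-hydroxybenzofuran-2(3H)-one
Conditions: p-TsOH·H2O (cat.), toluene, reflux, Dean–Stark
Reagents that add atoms: none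
Why: Acid-catalysed lactonisation (intramolecular Fischer esterification) driven by azeotropic removal of water, in which only the 2-OH can reach the carboxyl, so the 4-OH stays free.

Step 6
Reactants: 9 6-hydroxybenzofuran-2(3H)-one; 10 trimethyl orthoformate
Product: 12 (E)-6-acetoxy-3-(methoxymethylene)benzofuran-2(3H)-one (ring B fragment carrying C2, C3 and C4), via 6-acetoxybenzofuran-2(3H)-one 11 (not isolated)
Conditions: HC(OMe)3 (2 equiv), Ac2O (excess), 100–105 °C, MeOAc distilled off
Reagents that add atoms: acetic anhydride, CC(=O)OC(C)=O
Why: Alkoxymethylenation of an active methylene (Claisen-type condensation of the lactone CH2 with the dimethoxycarbenium ion from the orthoformate), with hot acetic anhydride acetylating the phenol and scavenging the methanol, as established for the unsubstituted benzofuranone.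

Step 7
Reactants: 7 5-methoxy-2-(2-methylbut-3-en-2-yl)benzene-1,3-diol; 12 (E)-6-acetoxy-3-(methoxymethylene)benzofuran-2(3H)-one
Product: 14 3-(4-acetoxy-2-hydroxyphenyl)-7-hydroxy-5-methoxy-8-(2-methylbut-3-en-2-yl)-2H-chromen-2-one (4'-O-acetyl target), via arylmethylene benzofuranone 13 (not isolated)
Conditions: glacial AcOH, 45–55 °C, N2
Reagents that add atoms: none
Why: Proposed new method: acetic acid activates the lactone carbonyl of the push-pull enol ether 12, a free ring carbon of 7 (ortho to one OH, para to the other, ortho to OMe) adds to the methoxymethylene carbon and methanol is lost, forming C4–C4a and giving arylmethylene lactone 13; after E/Z equilibration of this donor–acceptor alkene the flanking phenol adds to the lactone carbonyl and expels the ring B phenol, forming O1–C2. The closest known reaction types are the Pechmann-type condensation of phloroglucinol-class phenols with α-formyl or α-(alkoxymethylene) arylacetates to 3-arylcoumarins, amine addition–elimination at 3-(methoxymethylene)benzofuran-2(3H)-one, and the rearrangement of 3-(2-hydroxybenzylidene)benzofuran-2(3H)-ones into 3-(2-hydroxyphenyl)coumarins. The pyranone ring is closed by a 6-exo-trig acyl transfer at O1–C2 while the five-membered lactone opens, driven by formation of the aromatic coumarin and relief of furanone strain; no stereocentre is created. The step needs attack through carbon at a single ring position and an untouched vinyl group: the carbon between the hydroxyls of 7 is blocked and the two remaining carbons are equivalent, O-adducts revert whereas C-attack does not, the coumarin carbonyl deactivates ring A against a second annulation, and acetic acid is too weak to protonate the monosubstituted alkene or cleave the aryl acetate.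

Step 8
Reactants: 14 3-(4-acetoxy-2-hydroxyphenyl)-7-hydroxy-5-methoxy-8-(2-methylbut-3-en-2-yl)-2H-chromen-2-one
Product: 15 3-(2,4-dihydroxyphenyl)-7-hydroxy-5-methoxy-8-(2-methylbut-3-en-2-yl)-2H-chromen-2-one (target, CID10090416)
Conditions: K2CO3 (0.3 equiv), MeOH, 0 °C to rt; then AcOH to pH 5
Reagents that add atoms: none
Why: Base-catalysed methanolysis (transesterification) should cleave the aryl acetate much faster than the conjugated coumarin lactone, and any transient lactone opening recloses on neutralisation because the cinnamate geometry is fixed cis.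

**Compound list**

1 | 5-methoxyresorcinol | COc1cc(O)cc(O)c1 | starting material
2 | 1-methoxy-3,5-bis(methoxymethoxy)benzene | COCOc1cc(OC)cc(OCOC)c1 | intermediate
3 | [4-methoxy-2,6-bis(methoxymethoxy)phenyl]lithium | [Li]c1c(OCOC)cc(OC)cc1OCOC | intermediate
4 | 2-bromo-5-methoxy-1,3-bis(methoxymethoxy)benzene | COCOc1cc(OC)cc(OCOC)c1Br | intermediate
5 | prenylboronic acid pinacol ester | CC(C)=CCB1OC(C)(C)C(C)(C)O1 | starting material
6 | 5-methoxy-1,3-bis(methoxymethoxy)-2-(2-methylbut-3-en-2-yl)benzene | C=CC(C)(C)c1c(OCOC)cc(OC)cc1OCOC | intermediate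
7 | 5-methoxy-2-(2-methylbut-3-en-2-yl)benzene-1,3-diol | C=CC(C)(C)c1c(O)cc(OC)cc1O | intermediate
8 | 2,4-dihydroxyphenylacetic acid | OC(=O)Cc1ccc(O)cc1O | starting material
9 | 6-hydroxybenzofuran-2(3H)-one | O=C1Cc2ccc(O)cc2O1 | intermediate
10 | trimethyl orthoformate | COC(OC)OC | starting material
11 | 6-acetoxybenzofuran-2(3H)-one | CC(=O)Oc1ccc2c(c1)OC(=O)C2 | intermediate
12 | (E)-6-acetoxy-3-(methoxymethylene)benzofuran-2(3H)-one | CO/C=C1/C(=O)Oc2cc(OC(C)=O)ccc21 | intermediate
13 | (Z)-6-acetoxy-3-{[2,4-dihydroxy-6-methoxy-3-(2-methylbut-3-en-2-yl)phenyl]methylidene}benzofuran-2(3H)-one (in equilibrium with its E isomer) | C=CC(C)(C)c1c(O)cc(OC)c(/C=C2\C(=O)Oc3cc(OC(C)=O)ccc32)c1O | intermediate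
14 | 3-(4-acetoxy-2-hydroxyphenyl)-7-hydroxy-5-methoxy-8-(2-methylbut-3-en-2-yl)-2H-chromen-2-one | C=CC(C)(C)c1c(O)cc(OC)c2cc(-c3ccc(OC(C)=O)cc3O)c(=O)oc12 | intermediate
15 | 3-(2,4-dihydroxyphenyl)-7-hydroxy-5-methoxy-8-(2-methylbut-3-en-2-yl)-2H-chromen-2-one | C=CC(C)(C)c1c(O)cc(OC)c2cc(-c3ccc(O)cc3O)c(=O)oc12 | target

**Step count**

Total steps: 8. Longest linear sequence: 6 steps (steps 1, 2, 3, 4, 7, 8); the ring B branch (steps 5 and 6) joins at step 7.

**Steps most likely to fail**

1. Step 7 (proposed new method). Under weak acid the C-attack may be too slow, the phenol oxygen may instead open the activated aryl lactone or add reversibly to the enol ether, and the lactone transfer may stall at the arylmethylene stage. The fallback uses known chemistry, sets out from 7 and returns at 15. Vilsmeier–Haack formylation of 7 (POCl3, DMF, MeCN, 0 °C; aqueous NaOAc) at one of its two equivalent free ring carbons would give 2,4-dihydroxy-6-methoxy-3-(2-methylbut-3-en-2-yl)benzaldehyde F1. Perkin condensation of F1 with acid 8 (Ac2O, Et3N, 110 °C), the classical 3-arylcoumarin synthesis, would give 7-acetoxy-3-(2,4-diacetoxyphenyl)-5-methoxy-8-(2-methylbut-3-en-2-yl)-2H-chromen-2-one F2. Methanolysis of the three acetates (K2CO3, MeOH) would then give 15.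

2. Step 3. The tertiary σ-allyl palladium intermediate, crowded by two ortho acetal groups, may isomerise to the primary allyl before reductive elimination and so deliver the linear prenyl arene; protodebromination may also compete. The fallback builds the quaternary carbon stepwise, sets out from 4 and returns at 6. Palladium-catalysed coupling of 4 with the Reformatsky reagent BrZnCH2CO2t-Bu (Pd(dba)2, P(t-Bu)3, THF, rt) would give tert-butyl 2-[4-methoxy-2,6-bis(methoxymethoxy)phenyl]acetate F3. Two successive enolate methylations (LiN(i-Pr)2, MeI, THF, −78 °C to rt) would give tert-butyl 2-[4-methoxy-2,6-bis(methoxymethoxy)phenyl]-2-methylpropanoate F4. Reduction (LiAlH4, THF, reflux) would give 2-[4-methoxy-2,6-bis(methoxymethoxy)phenyl]-2-methylpropan-1-ol F5, and Dess–Martin oxidation would give 2-[4-methoxy-2,6-bis(methoxymethoxy)phenyl]-2-methylpropanal F6. Wittig methylenation (Ph3P=CH2 from Ph3PCH3Br and KOt-Bu, THF) would then give 6.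

3. Step 4. During acetal cleavage the phloroglucinol-like ring may be re-alkylated by methoxymethyl cations, the tertiary allyl group may migrate or be lost after ipso-protonation, or a hydroxyl may cyclise onto the alkene. The fallback removes the acetals before the allyl group is present, sets out from 4 and returns at 7. Acid methanolysis of 4 (HCl, MeOH, 40 °C) would give 2-bromo-5-methoxybenzene-1,3-diol F7. The γ-selective Suzuki–Miyaura coupling with 5 (Pd(OAc)2, t-BuXPhos, excess aq. K3PO4, THF, 40 °C) would then be run on the free, less hindered bromoresorcinol and give 7 directly, with no acid treatment of the allylated arene.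

**Further compounds**

F1 | step 7 | 2,4-dihydroxy-6-methoxy-3-(2-methylbut-3-en-2-yl)benzaldehyde | C=CC(C)(C)c1c(O)cc(OC)c(C=O)c1O
F2 | step 7 | 7-acetoxy-3-(2,4-diacetoxyphenyl)-5-methoxy-8-(2-methylbut-3-en-2-yl)-2H-chromen-2-one | C=CC(C)(C)c1c(OC(C)=O)cc(OC)c2cc(-c3ccc(OC(C)=O)cc3OC(C)=O)c(=O)oc12
F3 | step 3 | tert-butyl 2-[4-methoxy-2,6-bis(methoxymethoxy)phenyl]acetate | COCOc1cc(OC)cc(OCOC)c1CC(=O)OC(C)(C)C
F4 | step 3 | tert-butyl 2-[4-methoxy-2,6-bis(methoxymethoxy)phenyl]-2-methylpropanoate | COCOc1cc(OC)cc(OCOC)c1C(C)(C)C(=O)OC(C)(C)C
F5 | step 3 | 2-[4-methoxy-2,6-bis(methoxymethoxy)phenyl]-2-methylpropan-1-ol | COCOc1cc(OC)cc(OCOC)c1C(C)(C)CO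
F6 | step 3 | 2-[4-methoxy-2,6-bis(methoxymethoxy)phenyl]-2-methylpropanal | COCOc1cc(OC)cc(OCOC)c1C(C)(C)C=O
F7 | step 4 | 2-bromo-5-methoxybenzene-1,3-diol | COc1cc(O)c(Br)c(O)c1
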